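Everything rests on cutting the ten-membered carbocycle between C3 and C4, inside its Z-γ-hydroxy-enone (C1 ketone, C2=C3, C4 carbinol). An intramolecular Nozaki–Hiyama–Kishi addition of a (Z)-β-iodovinyl ketone to the C4 methyl ketone should close the ring and set the tertiary C4 centre in one operation. It exploits the cis C2=C3 geometry and the free C6 hydroxyl, β to the C4 ketone, as a chelating control element. The precursor is a trans-4,5-disubstituted α-methylene-γ-butyrolactone (C7, C8, C11, C12) carrying both arms, assembled by a stereospecific allylboration–lactonisation that relays a catalytically set C6 centre to C7 and C8; C10 comes from an oxazolidinone auxiliary.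

Key step: step 14

Remark on numbering: C1–C15 follow the germacranolide numbering of the target (C1 ketone, C2=C3, C4 carbinol bearing C15H3, C6 angelate carbon, C7/C8 lactone ring carbons, C10 bearing C14H2OH, C11=C13H2, C12 lactone carbonyl).
Assumption: (S,S)-ProPhenol/Me2Zn is taken to deliver the alkynyl group to the Si face of aldehyde 2 (4R in 5); if the sense is opposite, the (R,R)-ligand is used with no other change.
Remark: 27, 30 and 31 are drawn as open hydroxy-enones although they can equilibrate with the C1/C4 hemiketal.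

Step 1
Reactants: 1 ethyl 2-(2-methyl-1,3-dioxolan-2-yl)acetate
Product: 2 2-(2-methyl-1,3-dioxolan-2-yl)acetaldehyde
Conditions: i-Bu2AlH (1.05 equiv), CH2Cl2, −78 °C; aq. potassium sodium tartrate
Reagents that add atoms: none
Why: Partial ester reduction stops at the aluminium hemiacetal, stabilised at −78 °C by the neighbouring ketal oxygens, and releases the aldehyde on work-up (ester-to-aldehyde reduction).

Step 2
Reactants: 2 2-(2-methyl-1,3-dioxolan-2-yl)acetaldehyde; 3 methyl propiolate
Product: 5 methyl (4R)-4-hydroxy-5-(2-methyl-1,3-dioxolan-2-yl)pent-2-ynoate, via methylzinc alkynylide 4 (not isolated)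
Conditions: Me2Zn (3 equiv), (S,S)-ProPhenol (10 mol %), Ph3P=O (20 mol %), toluene, 0–4 °C
Reagents that add atoms: none
Why: Dinuclear-zinc ProPhenol-catalysed asymmetric alkynylation of an aldehyde, in which the chiral pocket selects the aldehyde face and sets C6 as R (catalyst control).

Step 3
Reactants: 5 methyl (4R)-4-hydroxy-5-(2-methyl-1,3-dioxolan-2-yl)pent-2-ynoate
Product: 6 methyl (4R)-4-(tert-butyldimethylsilyloxy)-5-(2-methyl-1,3-dioxolan-2-yl)pent-2-ynoate
Conditions: TBSOTf, 2,6-lutidine, CH2Cl2, −78 °C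
Reagents that add atoms: tert-butyldimethylsilyl trifluoromethanesulfonate, CC(C)(C)[Si](C)(C)OS(=O)(=O)C(F)(F)F
Why: O-silylation with a non-nucleophilic base, which avoids conjugate addition to the ynoate; the ketone ketal tolerates the silyl triflate at low temperature.

Step 4
Reactants: 6 methyl (4R)-4-(tert-butyldimethylsilyloxy)-5-(2-methyl-1,3-dioxolan-2-yl)pent-2-ynoate; 7 2-(iodomethyl)-4,4,5,5-tetramethyl-1,3,2-dioxaborolane
Product: 9 methyl (2Z,4R)-4-(tert-butyldimethylsilyloxy)-5-(2-methyl-1,3-dioxolan-2-yl)-2-[(4,4,5,5-tetramethyl-1,3,2-dioxaborolan-2-yl)methyl]pent-2-enoate, via α-aluminio acrylate 8 (not isolated)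
Conditions: i-Bu2AlH, HMPA, THF, 0 °C; then 7, 0 °C to rt
Reagents that add atoms: none
Why: Conjugate hydroalumination of the ynoate delivers H and Al syn, and C-alkylation of the α-aluminio acrylate by the iodomethylboronate with retention leaves C6 cis to the ester (Z), the geometry needed for a trans lactone (1,4-reduction/enolate-trapping route to 2-(alkoxycarbonyl)allylboronates).

Step 5
Reactants: 10 (R)-4-benzyl-1,3-oxazolidin-2-one; 11 pent-4-enoyl chloride
Product: 12 (4R)-4-benzyl-3-(pent-4-enoyl)-1,3-oxazolidin-2-one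
Conditions: Et3N, DMAP (cat.), CH2Cl2, 0 °C to rt
Reagents that add atoms: none
Why: DMAP-catalysed N-acylation of the oxazolidinone by the acid chloride.

Step 6
Reactants: 12 (4R)-4-benzyl-3-(pent-4-enoyl)-1,3-oxazolidin-2-one; 13 1,3,5-trioxane
Product: 15 (4R)-4-benzyl-3-[(2S)-2-(hydroxymethyl)pent-4-enoyl]-1,3-oxazolidin-2-one, via titanium enolate 14 (not isolated)
Conditions: TiCl4, i-Pr2NEt, CH2Cl2, 0 °C; then 13, TiCl4, 0 °C
Reagents that add atoms: none
Why: Evans alkylation of the chelated (Z)-titanium enolate with TiCl4-activated formaldehyde, which enters opposite the benzyl group and sets C10 as S (auxiliary control).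

Step 7
Reactants: 15 (4R)-4-benzyl-3-[(2S)-2-(hydroxymethyl)pent-4-enoyl]-1,3-oxazolidin-2-one
Product: 16 (2S)-2-(hydroxymethyl)-N-methoxy-N-methylpent-4-enamide
Conditions: MeNHOMe·HCl, AlMe3, CH2Cl2, −20 to 0 °C
Reagents that add atoms: N,O-dimethylhydroxylamine hydrochloride, CNOC.Cl
Why: Aluminium-amide transamidation, directed to the exocyclic carbonyl by the β-hydroxyl, gives the Weinreb amide without touching C10 and returns the auxiliary.

Step 8
Reactants: 16 (2S)-2-(hydroxymethyl)-N-methoxy-N-methylpent-4-enamide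
Product: 17 (2S)-2-[(tert-butyldiphenylsilyloxy)methyl]-N-methoxy-N-methylpent-4-enamide
Conditions: TBDPSCl, imidazole, CH2Cl2, rt
Reagents that add atoms: tert-butyl(chloro)diphenylsilane, CC(C)(C)[Si](Cl)(c1ccccc1)c1ccccc1
Why: Silylation of the primary alcohol with an acid-robust group that blocks oxa-Michael closure onto the later ynone and iodoenone.

Step 9
Reactants: 17 (2S)-2-[(tert-butyldiphenylsilyloxy)methyl]-N-methoxy-N-methylpent-4-enamide; 18 ethynylmagnesium bromide
Product: 19 (4S)-4-[(tert-butyldiphenylsilyloxy)methyl]hept-6-en-1-yn-3-one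
Conditions: THF, −20 to 0 °C; cold aq. NaHSO4
Reagents that add atoms: none
Why: Weinreb ketone synthesis, in which the stable magnesium chelate prevents over-addition and the cold acidic quench avoids epimerisation at C10 and amine addition to the ynone.

Step 10
Reactants: 19 (4S)-4-[(tert-butyldiphenylsilyloxy)methyl]hept-6-en-1-yn-3-one
Product: 20 (1Z,4S)-4-[(tert-butyldiphenylsilyloxy)methyl]-1-iodohepta-1,6-dien-3-one
Conditions: NaI, AcOH, rt, dark
Reagents that add atoms: sodium iodide, [Na+].[I-]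
Why: Conjugate hydroiodination of the ynone, where iodide adds to C3 and the allenol is protonated anti to give the kinetic Z-β-iodoenone; the isolated alkene does not react.

Step 11
Reactants: 20 (1Z,4S)-4-[(tert-butyldiphenylsilyloxy)methyl]-1-iodohepta-1,6-dien-3-one
Product: 22 (3S,5Z)-3-[(tert-butyldiphenylsilyloxy)methyl]-6-iodo-4-oxohex-5-enal, via vicinal diol 21 (not isolated)
Conditions: OsO4 (2 mol %), NaIO4, 2,6-lutidine, dioxane/H2O, rt
Reagents that add atoms: osmium tetroxide, O=[Os](=O)(=O)=O; sodium periodate, [Na+].[O-]I(=O)(=O)=O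
Why: Lemieux–Johnson oxidation, in which OsO4 dihydroxylates only the electron-rich terminal alkene and periodate cleaves the diol to the C8 aldehyde, leaving the electron-poor iodoenone intact.

Step 12
Reactants: 22 (3S,5Z)-3-[(tert-butyldiphenylsilyloxy)methyl]-6-iodo-4-oxohex-5-enal; 9 methyl (2Z,4R)-4-(tert-butyldimethylsilyloxy)-5-(2-methyl-1,3-dioxolan-2-yl)-2-[(4,4,5,5-tetramethyl-1,3,2-dioxaborolan-2-yl)methyl]pent-2-enoate
Product: 24 (4S,5R)-4-[(1R)-1-(tert-butyldimethylsilyloxy)-2-(2-methyl-1,3-dioxolan-2-yl)ethyl]-5-[(2S,4Z)-2-[(tert-butyldiphenylsilyloxy)methyl]-5-iodo-3-oxopent-4-en-1-yl]-3-methylideneoxolan-2-one, via homoallylic borate 23 (not isolated)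
Conditions: Sc(OTf)3 (10 mol %), toluene, 0 °C to rt; then p-TsOH (cat.), rt
Reagents that add atoms: none
Why: Lewis-acid-catalysed 2-(alkoxycarbonyl)allylboration through a closed chair transition state, then lactonisation: the Z geometry of 9 puts C6 equatorial and fixes 7,8-anti (trans lactone), while A(1,3) strain with the ester holds H-6 in the alkene plane so that the aldehyde should add anti to the C5 branch and syn to the silyloxy oxygen, relaying 6R to 7S and 8R (substrate control); the silyl ether on O6 ensures that only O8 lactonises, and the ketones do not react with the boronate.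

Step 13
Reactants: 24 (4S,5R)-4-[(1R)-1-(tert-butyldimethylsilyloxy)-2-(2-methyl-1,3-dioxolan-2-yl)ethyl]-5-[(2S,4Z)-2-[(tert-butyldiphenylsilyloxy)methyl]-5-iodo-3-oxopent-4-en-1-yl]-3-methylideneoxolan-2-one
Product: 25 (4R,5R)-4-[(1R)-1-hydroxy-3-oxobutyl]-5-[(2S,4Z)-2-[(tert-butyldiphenylsilyloxy)methyl]-5-iodo-3-oxopent-4-en-1-yl]-3-methylideneoxolan-2-one
Conditions: 48% aq. HF, MeCN, 0 °C to rt
Reagents that add atoms: water, O
Why: Acidic deprotection in which aqueous HF hydrolyses the dioxolane and cleaves the secondary TBS ether, while the far more acid-stable primary TBDPS ether, the lactone and the Z-iodoenone should survive (spatial arrangement unchanged; the C7 descriptor changes only by priority).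

Step 14
Reactants: 25 (4R,5R)-4-[(1R)-1-hydroxy-3-oxobutyl]-5-[(2S,4Z)-2-[(tert-butyldiphenylsilyloxy)methyl]-5-iodo-3-oxopent-4-en-1-yl]-3-methylideneoxolan-2-one
Product: 27 (2Z,4R,6R,7R,8R,10S)-14-(tert-butyldiphenylsilyloxy)-4,6-dihydroxy-1-oxogermacra-2,11(13)-dien-12,8-olide, via alkenylchromium dichloride 26 (not isolated)
Conditions: CrCl2 (10 equiv), NiCl2 (5 mol %), degassed DMSO/THF, 0.002 M, slow addition, rt to 40 °C
Reagents that add atoms: none
Why: Zerovalent nickel, formed from NiCl2 by CrCl2, inserts into the carbon–iodine bond of the (Z)-β-iodoenone, transmetalation gives the alkenylchromium 26 (trivalent chromium) with retention of the Z geometry, which internal coordination of the C1 carbonyl to chromium further favours, and this adds 1,2 to the C4 methyl ketone. The closest known reaction type is the Nozaki–Hiyama–Kishi macrocyclisation of alkenyl iodides onto aldehydes, established for ten-membered rings, together with intramolecular Ni/Cr additions to ketones in smaller rings. The ten-membered carbocycle closes in a 10-exo-trig mode by attack on the C4 carbonyl, and no other ring forms. The new C4 centre is controlled by the free C6 hydroxyl: chromium bridges O6 and the C4 carbonyl in a six-membered chelate and the tethered alkenyl group enters anti to C7, which should give the 4,6-anti diol (4R) with the methyl group on the outside of the forming ring. The step needs chemoselectivity for the C4 ketone over the enone and lactone carbonyls and the exocyclic acrylate, which the low basicity and carbonyl selectivity of organochromium reagents provide, and cyclisation must outrun oligomerisation, which high dilution, slow addition and the pre-bent Z-alkene on the trans-lactone scaffold secure.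

Step 15
Reactants: 27 (2Z,4R,6R,7R,8R,10S)-14-(tert-butyldiphenylsilyloxy)-4,6-dihydroxy-1-oxogermacra-2,11(13)-dien-12,8-olide; 28 angelic acid ((Z)-2-methylbut-2-enoic acid)
Product: 30 (2Z,4R,6R,7S,8R,10S)-6-angeloyloxy-14-(tert-butyldiphenylsilyloxy)-4-hydroxy-1-oxogermacra-2,11(13)-dien-12,8-olide, via mixed anhydride 29 (not isolated)
Conditions: 28, 2,4,6-trichlorobenzoyl chloride, Et3N, toluene, rt; then 27, 75 °C
Reagents that add atoms: none
Why: Yamaguchi esterification with the preformed angelic mixed anhydride acylates the secondary C6 hydroxyl without Z-to-E isomerisation of the angelate, and the tertiary C4 hydroxyl is too hindered to react.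

Step 16
Reactants: 30 (2Z,4R,6R,7S,8R,10S)-6-angeloyloxy-14-(tert-butyldiphenylsilyloxy)-4-hydroxy-1-oxogermacra-2,11(13)-dien-12,8-olide
Product: 31 (2Z,4R,6R,7S,8R,10S)-6-angeloyloxy-4,14-dihydroxy-1-oxogermacra-2,11(13)-dien-12,8-olide (CNP0219400.1)
Conditions: HF·pyridine, pyridine/THF, 0 °C to rt
Reagents that add atoms: none
Why: Fluoride desilylation under buffered, non-basic conditions should free the C14 hydroxyl without β-elimination, epimerisation at C10 or acyl migration.

Compound list
1 | ethyl 2-(2-methyl-1,3-dioxolan-2-yl)acetate | CCOC(=O)CC1(C)OCCO1 | starting material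
2 | 2-(2-methyl-1,3-dioxolan-2-yl)acetaldehyde | O=CCC1(C)OCCO1 | intermediate
3 | methyl propiolate | C#CC(=O)OC | starting material
4 | methyl 3-(methylzincio)prop-2-ynoate (zinc alkynylide) | C[Zn]C#CC(=O)OC | intermediate (not isolated)
5 | methyl (4R)-4-hydroxy-5-(2-methyl-1,3-dioxolan-2-yl)pent-2-ynoate | COC(=O)C#C[C@H](O)CC1(C)OCCO1 | intermediate
6 | methyl (4R)-4-(tert-butyldimethylsilyloxy)-5-(2-methyl-1,3-dioxolan-2-yl)pent-2-ynoate | COC(=O)C#C[C@H](O[Si](C)(C)C(C)(C)C)CC1(C)OCCO1 | intermediate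
7 | 2-(iodomethyl)-4,4,5,5-tetramethyl-1,3,2-dioxaborolane | ICB1OC(C)(C)C(C)(C)O1 | starting material
8 | methyl (2E,4R)-2-(diisobutylaluminio)-4-(tert-butyldimethylsilyloxy)-5-(2-methyl-1,3-dioxolan-2-yl)pent-2-enoate (Al cis to H-7) | COC(=O)/C(=C\[C@H](O[Si](C)(C)C(C)(C)C)CC1(C)OCCO1)[Al](CC(C)C)CC(C)C | intermediate (not isolated)
9 | methyl (2Z,4R)-4-(tert-butyldimethylsilyloxy)-5-(2-methyl-1,3-dioxolan-2-yl)-2-[(4,4,5,5-tetramethyl-1,3,2-dioxaborolan-2-yl)methyl]pent-2-enoate | COC(=O)/C(CB1OC(C)(C)C(C)(C)O1)=C\[C@H](O[Si](C)(C)C(C)(C)C)CC1(C)OCCO1 | intermediate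
10 | (R)-4-benzyl-1,3-oxazolidin-2-one | O=C1N[C@H](Cc2ccccc2)CO1 | starting material
11 | pent-4-enoyl chloride | C=CCCC(Cl)=O | starting material
12 | (4R)-4-benzyl-3-(pent-4-enoyl)-1,3-oxazolidin-2-one | C=CCCC(=O)N1[C@H](Cc2ccccc2)COC1=O | intermediate
13 | 1,3,5-trioxane | C1OCOCO1 | starting material
14 | trichlorotitanium (Z)-enolate of 12 | C=CC/C=C(\O[Ti](Cl)(Cl)Cl)N1[C@H](Cc2ccccc2)COC1=O | intermediate (not isolated)
15 | (4R)-4-benzyl-3-[(2S)-2-(hydroxymethyl)pent-4-enoyl]-1,3-oxazolidin-2-one | C=CC[C@@H](CO)C(=O)N1[C@H](Cc2ccccc2)COC1=O | intermediate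
16 | (2S)-2-(hydroxymethyl)-N-methoxy-N-methylpent-4-enamide | C=CC[C@@H](CO)C(=O)N(C)OC | intermediate
17 | (2S)-2-[(tert-butyldiphenylsilyloxy)methyl]-N-methoxy-N-methylpent-4-enamide | C=CC[C@@H](CO[Si](c1ccccc1)(c1ccccc1)C(C)(C)C)C(=O)N(C)OC | intermediate
18 | ethynylmagnesium bromide | C#C[Mg]Br | starting material
19 | (4S)-4-[(tert-butyldiphenylsilyloxy)methyl]hept-6-en-1-yn-3-one | C=CC[C@@H](CO[Si](c1ccccc1)(c1ccccc1)C(C)(C)C)C(=O)C#C | intermediate
20 | (1Z,4S)-4-[(tert-butyldiphenylsilyloxy)methyl]-1-iodohepta-1,6-dien-3-one | C=CC[C@@H](CO[Si](c1ccccc1)(c1ccccc1)C(C)(C)C)C(=O)/C=C\I | intermediate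
21 | (1Z,4S)-4-[(tert-butyldiphenylsilyloxy)methyl]-6,7-dihydroxy-1-iodohept-1-en-3-one (C6 epimers) | OCC(O)C[C@@H](CO[Si](c1ccccc1)(c1ccccc1)C(C)(C)C)C(=O)/C=C\I | intermediate (not isolated)
22 | (3S,5Z)-3-[(tert-butyldiphenylsilyloxy)methyl]-6-iodo-4-oxohex-5-enal | O=CC[C@@H](CO[Si](c1ccccc1)(c1ccccc1)C(C)(C)C)C(=O)/C=C\I | intermediate
23 | open-chain anti homoallylic borate (O8–B pinacol ester of the C7/C8 hydroxy methyl ester; 6R,7S,8R,10S in target numbering) | C=C(C(=O)OC)[C@H]([C@H](O[Si](C)(C)C(C)(C)C)CC1(C)OCCO1)[C@H](OB1OC(C)(C)C(C)(C)O1)C[C@@H](CO[Si](c1ccccc1)(c1ccccc1)C(C)(C)C)C(=O)/C=C\I | intermediate (not isolated)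
24 | (4S,5R)-4-[(1R)-1-(tert-butyldimethylsilyloxy)-2-(2-methyl-1,3-dioxolan-2-yl)ethyl]-5-[(2S,4Z)-2-[(tert-butyldiphenylsilyloxy)methyl]-5-iodo-3-oxopent-4-en-1-yl]-3-methylideneoxolan-2-one | C=C1C(=O)O[C@H](C[C@@H](CO[Si](c2ccccc2)(c2ccccc2)C(C)(C)C)C(=O)/C=C\I)[C@H]1[C@H](O[Si](C)(C)C(C)(C)C)CC3(C)OCCO3 | intermediate
25 | (4R,5R)-4-[(1R)-1-hydroxy-3-oxobutyl]-5-[(2S,4Z)-2-[(tert-butyldiphenylsilyloxy)methyl]-5-iodo-3-oxopent-4-en-1-yl]-3-methylideneoxolan-2-one | C=C1C(=O)O[C@H](C[C@@H](CO[Si](c2ccccc2)(c2ccccc2)C(C)(C)C)C(=O)/C=C\I)[C@H]1[C@H](O)CC(C)=O | intermediate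
26 | (Z)-alkenylchromium dichloride derived from 25 (Cr on C3) | C=C1C(=O)O[C@H](C[C@@H](CO[Si](c2ccccc2)(c2ccccc2)C(C)(C)C)C(=O)/C=C\[Cr](Cl)Cl)[C@H]1[C@H](O)CC(C)=O | intermediate (not isolated)
27 | (2Z,4R,6R,7R,8R,10S)-14-(tert-butyldiphenylsilyloxy)-4,6-dihydroxy-1-oxogermacra-2,11(13)-dien-12,8-olide (same spatial arrangement as the target; C7 descriptor differs by priority only) | C=C1C(=O)O[C@@H]2C[C@@H](CO[Si](c3ccccc3)(c3ccccc3)C(C)(C)C)C(=O)/C=C\[C@](C)(O)C[C@@H](O)[C@@H]12 | intermediate
28 | angelic acid, (Z)-2-methylbut-2-enoic acid | C/C=C(/C)C(=O)O | starting material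
29 | angelic 2,4,6-trichlorobenzoic anhydride | C/C=C(/C)C(=O)OC(=O)c1c(Cl)cc(Cl)cc1Cl | intermediate (not isolated)
30 | (2Z,4R,6R,7S,8R,10S)-6-angeloyloxy-14-(tert-butyldiphenylsilyloxy)-4-hydroxy-1-oxogermacra-2,11(13)-dien-12,8-olide | C=C1C(=O)O[C@@H]2C[C@@H](CO[Si](c3ccccc3)(c3ccccc3)C(C)(C)C)C(=O)/C=C\[C@](C)(O)C[C@@H](OC(=O)/C(C)=C\C)[C@@H]12 | intermediate
31 | (2Z,4R,6R,7S,8R,10S)-6-angeloyloxy-4,14-dihydroxy-1-oxogermacra-2,11(13)-dien-12,8-olide (CNP0219400.1) | C=C1C(=O)O[C@@H]2C[C@@H](CO)C(=O)/C=C\[C@](C)(O)C[C@@H](OC(=O)/C(C)=C\C)[C@@H]12 | target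

Total step count: 16. Longest linear sequence: 12 steps (steps 5–11, then 12–16, from 10 and 11); the boronate branch (steps 1–4) joins at step 12.

Steps most likely to fail

Step 14. The electron-poor alkenylchromium from the β-iodoenone may add too slowly to a ketone, so that protodeiodination or oligomerisation wins, or the C4 face may not follow the chelate model. The fallback takes the C1 carbonyl out of conjugation for the ring closure and sets out from 24. Luche reduction (NaBH4, CeCl3·7H2O, MeOH, −78 °C) of the enone carbonyl gives the C1 allylic alcohol F1 (both C1 epimers are usable). Aqueous HF in MeCN then frees the C4 ketone and the C6 hydroxyl to give the diol ketone F2. The same CrCl2/NiCl2 conditions now act on an ordinary, more nucleophilic (Z)-alkenyl iodide and should close the macrocyclic triol F3. MnO2 in CH2Cl2 oxidises only the allylic C1 hydroxyl and comes back to the route at 27.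

Step 12. The facial selectivity at C7 relative to C6 may be poor, or may favour addition anti to the silyloxy group, which would give the 7R,8S lactone. The fallback moves C6 control to a later, catalyst-controlled step and sets out from 22. Methyl 4,4-diethoxybut-2-ynoate F4 (from commercial 3,3-diethoxyprop-1-yne, n-BuLi, methyl chloroformate) is converted by the step 4 protocol into the achiral acetal allylboronate F5. Allylboration of 22 under a chiral phosphoric acid, the enantiomer of TRIP matched to 8R (catalyst control of the aldehyde face, chair transition state for 7,8-anti), followed by acid lactonisation gives the trans-lactone acetal F6. Mild hydrolysis (aq. TFA, CH2Cl2, 0 °C) gives the lactone aldehyde F7. An L-proline-catalysed aldol with acetone then sets C6 as R on this α-branched aldehyde and comes back to the route at 25.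

Step 4. Trapping of the α-aluminio acrylate may be slow or may scramble the alkene geometry through the allenolate, and over-reduction of the ester can compete. The fallback builds the same bond by cross-coupling and sets out from 6. Syn-hydrostannation (Bu3SnH, Pd(PPh3)4, THF) gives the α-stannyl enoate F8 with tin cis to H-7. Iododestannylation (iodine, CH2Cl2, 0 °C) gives with retention the α-iodo enoate F9. Negishi coupling with (pinacolatoboryl)methylzinc iodide F10 (from 7 and zinc dust) under Pd(PPh3)4 comes back to the route at 9, with the Z geometry fixed by the hydrostannation.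

Further compounds
F1 | step 14 | C1 allylic alcohol of 24 (Luche product, C1 epimers) | C=C1C(=O)O[C@H](C[C@@H](CO[Si](c2ccccc2)(c2ccccc2)C(C)(C)C)C(O)/C=C\I)[C@H]1[C@H](O[Si](C)(C)C(C)(C)C)CC3(C)OCCO3
F2 | step 14 | diol ketone seco compound (C1 and C6 hydroxyls free, C4 ketone) | C=C1C(=O)O[C@H](C[C@@H](CO[Si](c2ccccc2)(c2ccccc2)C(C)(C)C)C(O)/C=C\I)[C@H]1[C@H](O)CC(C)=O
F3 | step 14 | macrocyclic 1,4,6-triol (C1 epimers, 14-O-TBDPS) | C=C1C(=O)O[C@@H]2C[C@@H](CO[Si](c3ccccc3)(c3ccccc3)C(C)(C)C)C(O)/C=C\[C@](C)(O)C[C@@H](O)[C@@H]12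
F4 | step 12 | methyl 4,4-diethoxybut-2-ynoate | CCOC(OCC)C#CC(=O)OC
F5 | step 12 | methyl (2Z)-4,4-diethoxy-2-[(4,4,5,5-tetramethyl-1,3,2-dioxaborolan-2-yl)methyl]but-2-enoate | COC(=O)/C(CB1OC(C)(C)C(C)(C)O1)=C\C(OCC)OCC
F6 | step 12 | trans-lactone bearing the C6 diethyl acetal | C=C1C(=O)O[C@H](C[C@@H](CO[Si](c2ccccc2)(c2ccccc2)C(C)(C)C)C(=O)/C=C\I)[C@H]1C(OCC)OCC
F7 | step 12 | trans-lactone C6 aldehyde | C=C1C(=O)O[C@H](C[C@@H](CO[Si](c2ccccc2)(c2ccccc2)C(C)(C)C)C(=O)/C=C\I)[C@H]1C=O
F8 | step 4 | methyl (2E,4R)-4-(tert-butyldimethylsilyloxy)-5-(2-methyl-1,3-dioxolan-2-yl)-2-(tributylstannyl)pent-2-enoate | COC(=O)/C(=C\[C@H](O[Si](C)(C)C(C)(C)C)CC1(C)OCCO1)[Sn](CCCC)(CCCC)CCCC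
F9 | step 4 | methyl (2E,4R)-4-(tert-butyldimethylsilyloxy)-2-iodo-5-(2-methyl-1,3-dioxolan-2-yl)pent-2-enoate | COC(=O)/C(I)=C\[C@H](O[Si](C)(C)C(C)(C)C)CC1(C)OCCO1
F10 | step 4 | [(4,4,5,5-tetramethyl-1,3,2-dioxaborolan-2-yl)methyl]zinc iodide | I[Zn]CB1OC(C)(C)C(C)(C)O1
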